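**Plan**

- Retrosynthetic cuts, in order: C3–OH back to a C3–OMe ketal; the C6–CH3 bond (methyl onto a cyclic peroxycarbenium ion); both C–O bonds of the O1–O2 bridge (giving an acyclic 3,6-diketone plus H2O2); the bond from C6 to the side-chain CH2 as an acyl–alkyl bond; C3–CH2CO2Me (malonate acylation); C4–C5 and C2′–CH3 (auxiliary alkylations; C2′ is the methyl-bearing side-chain carbon).
- Enabling feature: C3 and C6 of the 1,2-dioxane each carry one oxygen of the O–O bridge and sit 1,4 to each other. The ring is therefore a 1,4-diketone clipped by H2O2, and C6 is a latent ketone carbon whose bond to the side-chain CH2 is an acyl–alkyl bond.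
- Forward: the side-chain iodide (4 steps) and a succinate thioester (3 steps) are joined at the C6–CH2 bond to give a 4-keto imide. The imide is turned into the β-keto ester, the only ring (the 1,2-dioxane) is closed by peroxide clipping, then C6 is methylated and the C3 ketal hydrolysed.
- Stereochemistry: C2′ (R) and C4 (R) come from two Evans alkylations. C6 (S) comes from axial methyl transfer to the half-chair peroxycarbenium ion, anti to the equatorial C4 methyl. C3 (S) comes from anomeric equilibration of the hemiketal.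

Key step: step 8

Remark: the C3 hemiketal of the target is taken to be the thermodynamic anomer (axial OH, cis to the C4 methyl), so it is set by equilibration and not by a dedicated step.

**Route**

Step 1
Reactants: 1 10-phenyldecanoic acid; 2 (4R)-4-benzyl-1,3-oxazolidin-2-one
Product: 4 (4R)-4-benzyl-3-(10-phenyldecanoyl)-1,3-oxazolidin-2-one, via mixed pivalic anhydride 3 (not isolated)
Conditions: PivCl, Et3N, THF, −20 °C; then 2, LiCl, −20 °C to rt
Reagents that add atoms: none
Why: N-acylation of the oxazolidinone through the mixed pivalic anhydride is a standard way to load an Evans auxiliary, the nitrogen attacking the unhindered acyl carbon.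

Step 2
Reactants: 4 (4R)-4-benzyl-3-(10-phenyldecanoyl)-1,3-oxazolidin-2-one
Product: 6 (4R)-4-benzyl-3-[(2R)-2-methyl-10-phenyldecanoyl]-1,3-oxazolidin-2-one, via sodium enolate 5 (not isolated)
Conditions: NaN(SiMe3)2, THF, −78 °C; then MeI, −78 °C
Reagents that add atoms: iodomethane, CI
Why: Evans alkylation, in which the chelated sodium (Z)-enolate is methylated on the face opposite the benzyl group and so sets the future side-chain stereocenter as R.

Step 3
Reactants: 6 (4R)-4-benzyl-3-[(2R)-2-methyl-10-phenyldecanoyl]-1,3-oxazolidin-2-one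
Product: 7 (2R)-2-methyl-10-phenyldecan-1-ol
Conditions: LiBH4, H2O (1 equiv), Et2O, 0 °C
Reagents that add atoms: none
Why: Reductive auxiliary cleavage, in which LiBH4 reduces the exocyclic imide carbonyl to the primary alcohol without touching the stereocenter and releases the auxiliary for recovery.

Step 4
Reactants: 7 (2R)-2-methyl-10-phenyldecan-1-ol
Product: 8 (2R)-1-iodo-2-methyl-10-phenyldecane
Conditions: PPh3, I2, imidazole, CH2Cl2, 0 °C to rt
Reagents that add atoms: iodine, II
Why: Appel-type iodination replaces the primary hydroxyl by SN2 at CH2 and leaves the adjacent stereocenter untouched.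

Step 5
Reactants: 9 (4S)-4-benzyl-3-propanoyl-1,3-oxazolidin-2-one; 10 tert-butyl bromoacetate
Product: 12 tert-butyl (3R)-4-[(4S)-4-benzyl-2-oxo-1,3-oxazolidin-3-yl]-3-methyl-4-oxobutanoate, via sodium enolate 11 (not isolated)
Conditions: NaN(SiMe3)2, THF, −78 °C; then 10, −78 to −40 °C
Reagents that add atoms: none
Why: Evans alkylation, in which the sodium (Z)-enolate is alkylated by the reactive α-bromo ester anti to the benzyl group and so sets the methyl-bearing carbon (future C4 of the ring) as R.

Step 6
Reactants: 12 tert-butyl (3R)-4-[(4S)-4-benzyl-2-oxo-1,3-oxazolidin-3-yl]-3-methyl-4-oxobutanoate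
Product: 13 (3R)-4-[(4S)-4-benzyl-2-oxo-1,3-oxazolidin-3-yl]-3-methyl-4-oxobutanoic acid
Conditions: CF3CO2H, CH2Cl2, rt
Reagents that add atoms: none
Why: Acidolysis of the tert-butyl ester (loss of isobutene) frees the acid, the imide and the stereocenter being stable to trifluoroacetic acid.

Step 7
Reactants: 13 (3R)-4-[(4S)-4-benzyl-2-oxo-1,3-oxazolidin-3-yl]-3-methyl-4-oxobutanoic acid
Product: 14 S-ethyl (3R)-4-[(4S)-4-benzyl-2-oxo-1,3-oxazolidin-3-yl]-3-methyl-4-oxobutanethioate
Conditions: EtSH, DCC, DMAP (cat.), CH2Cl2, 0 °C to rt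
Reagents that add atoms: ethanethiol, CCS
Why: Steglich thioesterification gives the acyl donor for the coupling, and the stereocenter is β to the activated carbonyl so it cannot epimerise through it.

Step 8
Reactants: 8 (2R)-1-iodo-2-methyl-10-phenyldecane; 14 S-ethyl (3R)-4-[(4S)-4-benzyl-2-oxo-1,3-oxazolidin-3-yl]-3-methyl-4-oxobutanethioate
Product: 16 (4S)-4-benzyl-3-[(2R,6R)-2,6-dimethyl-4-oxo-14-phenyltetradecanoyl]-1,3-oxazolidin-2-one, via alkylzinc iodide 15 (not isolated)
Conditions: Zn dust (activated with 1,2-dibromoethane and Me3SiCl), THF, 40 °C; then 14, PdCl2(PPh3)2 (5 mol %), toluene, rt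
Reagents that add atoms: none
Why: Zinc inserts into the C–I bond of 8; zerovalent palladium (formed from PdCl2(PPh3)2 and the organozinc) adds oxidatively into the acyl C–S bond of 14, the alkyl group is transmetalated from zinc, and reductive elimination forms the ketone, joining the side-chain CH2 to the carbon that becomes C6 of the ring. The closest known reaction type is the Fukuyama coupling of S-ethyl thioesters with functionalised primary alkylzinc iodides. No ring is closed and no stereocenter is made; the step is chosen because it delivers C6 at the ketone oxidation level, 1,4 to the C3 acyl carbon, which is what the later peroxide clip and axial methylation require. The two existing stereocenters are safe, since the one in 15 is β to zinc and the one in 14 is β to the reacting carbonyl, so neither can be lost by enolisation at the reacting centers. The selectivity needed is acyl transfer at the thioester only, which is secured because oxidative addition is specific for the C–S bond and alkylzinc iodides do not add to the imide or to the ketone that is formed.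

Step 9
Reactants: 16 (4S)-4-benzyl-3-[(2R,6R)-2,6-dimethyl-4-oxo-14-phenyltetradecanoyl]-1,3-oxazolidin-2-one
Product: 18 (2R,6R)-2,6-dimethyl-4-oxo-14-phenyltetradecanoic acid, via lithium peroxycarboxylate 17 (not isolated)
Conditions: LiOH, H2O2 (30% aq), THF/H2O, 0 °C; then Na2SO3 (aq); then HCl (aq) to pH 2
Reagents that add atoms: hydrogen peroxide, OO
Why: Standard Evans auxiliary hydrolysis, in which hydroperoxide anion attacks the exocyclic imide carbonyl selectively, sulfite reduces the peracid salt, and the α-stereocenter should be retained under the cold, weakly basic conditions.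

Step 10
Reactants: 18 (2R,6R)-2,6-dimethyl-4-oxo-14-phenyltetradecanoic acid; 19 potassium methyl malonate
Product: 22 methyl (4R,8R)-4,8-dimethyl-3,6-dioxo-16-phenylhexadecanoate, via acyl imidazolide 20 (not isolated), via magnesium methyl malonate 21 (not isolated)
Conditions: 18, carbonyldiimidazole, THF, rt; separately 19, MgCl2, Et3N, MeCN, rt; combine, rt to 40 °C; then HCl (aq)
Reagents that add atoms: none
Why: Masamune homologation, in which the acyl imidazolide C-acylates the magnesium malonate enolate and decarboxylation on acidic work-up gives the β-keto ester under near-neutral conditions that should not epimerise C4.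

Step 11
Reactants: 22 methyl (4R,8R)-4,8-dimethyl-3,6-dioxo-16-phenylhexadecanoate
Product: 24 methyl 2-[(3S,4R,6S)-3,6-dimethoxy-4-methyl-6-[(2R)-2-methyl-10-phenyldecyl]-1,2-dioxan-3-yl]acetate, via cyclic bis-hemiketal 23 (not isolated)
Conditions: urea–hydrogen peroxide (1.5 equiv), camphorsulfonic acid (cat.), MeOH, 0 °C; then HC(OMe)3, rt
Reagents that add atoms: hydrogen peroxide (as its urea adduct), OO; methanol, CO
Why: Acid-catalysed peroxyketalisation, in which H2O2 adds to the unhindered C6 ketone, the hydroperoxide closes 6-exo-trig on the C3 ketone to form the 1,2-dioxane, and both anomeric hydroxyls exchange for methoxy under thermodynamic (anomeric) control, the ketal configurations being of no consequence later because C6 is ionised in step 12 and C3 is equilibrated in step 13.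

Step 12
Reactants: 24 methyl 2-[(3S,4R,6S)-3,6-dimethoxy-4-methyl-6-[(2R)-2-methyl-10-phenyldecyl]-1,2-dioxan-3-yl]acetate
Product: 26 methyl 2-[(3S,4R,6S)-3-methoxy-4,6-dimethyl-6-[(2R)-2-methyl-10-phenyldecyl]-1,2-dioxan-3-yl]acetate, via peroxycarbenium triflate 25 (not isolated)
Conditions: Me3SiOTf (1.2 equiv), AlMe3 (3 equiv), CH2Cl2, −78 °C; then Rochelle salt (aq)
Reagents that add atoms: trimethylaluminium, C[Al](C)C
Why: Proposed new method: Me3SiOTf should ionise the C6 methoxy group selectively (the C3 ketal is deactivated by the adjacent CH2CO2Me) to the cyclic peroxycarbenium ion, whose half-chair carries the C4 methyl pseudoequatorial and the C3 methoxy pseudoaxial, and AlMe3 should deliver methyl along the axial trajectory on the face anti to the C4 methyl through a chair-like transition state, which places the new methyl axial and trans to the C4 methyl and the side chain equatorial, that is 6S; the closest known reaction types are the Lewis acid-mediated substitution of 3-alkoxy-1,2-dioxanes and 3-alkoxy-1,2-dioxolanes by allylsilanes and silyl enol ethers through peroxycarbenium ions, and the AlMe3 C-methylation of cyclic ketals and glycosyl-type donors, including trioxane lactol derivatives that carry an endoperoxide.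

Step 13
Reactants: 26 methyl 2-[(3S,4R,6S)-3-methoxy-4,6-dimethyl-6-[(2R)-2-methyl-10-phenyldecyl]-1,2-dioxan-3-yl]acetate
Product: 27 methyl 2-[(3S,4R,6S)-3-hydroxy-4,6-dimethyl-6-[(2R)-2-methyl-10-phenyldecyl]-1,2-dioxan-3-yl]acetate
Conditions: p-TsOH·H2O (0.2 equiv), THF/H2O 3:1, rt
Reagents that add atoms: water, O
Why: Acid-catalysed hydrolysis of the C3 peroxyketal to the hemiketal (the reverse of the known acid-catalysed ketalisation of 3-hydroxy-1,2-dioxane-3-acetates in methanol), after which ring–chain equilibration should settle C3 in the anomerically favoured 3S form with axial OH cis to the C4 methyl.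

**Compound list**

1 | 10-phenyldecanoic acid | OC(=O)CCCCCCCCCc1ccccc1 | starting material
2 | (4R)-4-benzyl-1,3-oxazolidin-2-one | O=C1N[C@H](Cc2ccccc2)CO1 | starting material
3 | 2,2-dimethylpropanoic 10-phenyldecanoic anhydride (mixed pivalic anhydride) | CC(C)(C)C(=O)OC(=O)CCCCCCCCCc1ccccc1 | intermediate (not isolated)
4 | (4R)-4-benzyl-3-(10-phenyldecanoyl)-1,3-oxazolidin-2-one | O=C(CCCCCCCCCc1ccccc1)N1[C@H](Cc2ccccc2)COC1=O | intermediate
5 | sodium (Z)-enolate of 4 | [Na+].[O-]/C(=C\CCCCCCCCc1ccccc1)N1[C@H](Cc2ccccc2)COC1=O | intermediate (not isolated)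
6 | (4R)-4-benzyl-3-[(2R)-2-methyl-10-phenyldecanoyl]-1,3-oxazolidin-2-one | O=C([C@H](C)CCCCCCCCc1ccccc1)N1[C@H](Cc2ccccc2)COC1=O | intermediate
7 | (2R)-2-methyl-10-phenyldecan-1-ol | OC[C@H](C)CCCCCCCCc1ccccc1 | intermediate
8 | (2R)-1-iodo-2-methyl-10-phenyldecane | IC[C@H](C)CCCCCCCCc1ccccc1 | intermediate
9 | (4S)-4-benzyl-3-propanoyl-1,3-oxazolidin-2-one | CCC(=O)N1[C@@H](Cc2ccccc2)COC1=O | starting material
10 | tert-butyl bromoacetate | CC(C)(C)OC(=O)CBr | starting material
11 | sodium (Z)-enolate of 9 | [Na+].[O-]/C(=C\C)N1[C@@H](Cc2ccccc2)COC1=O | intermediate (not isolated)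
12 | tert-butyl (3R)-4-[(4S)-4-benzyl-2-oxo-1,3-oxazolidin-3-yl]-3-methyl-4-oxobutanoate | CC(C)(C)OC(=O)C[C@@H](C)C(=O)N1[C@@H](Cc2ccccc2)COC1=O | intermediate
13 | (3R)-4-[(4S)-4-benzyl-2-oxo-1,3-oxazolidin-3-yl]-3-methyl-4-oxobutanoic acid | OC(=O)C[C@@H](C)C(=O)N1[C@@H](Cc2ccccc2)COC1=O | intermediate
14 | S-ethyl (3R)-4-[(4S)-4-benzyl-2-oxo-1,3-oxazolidin-3-yl]-3-methyl-4-oxobutanethioate | CCSC(=O)C[C@@H](C)C(=O)N1[C@@H](Cc2ccccc2)COC1=O | intermediate
15 | [(2R)-2-methyl-10-phenyldecyl]zinc iodide | I[Zn]C[C@H](C)CCCCCCCCc1ccccc1 | intermediate (not isolated)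
16 | (4S)-4-benzyl-3-[(2R,6R)-2,6-dimethyl-4-oxo-14-phenyltetradecanoyl]-1,3-oxazolidin-2-one | O=C(C[C@H](C)CCCCCCCCc1ccccc1)C[C@@H](C)C(=O)N1[C@@H](Cc2ccccc2)COC1=O | intermediate
17 | lithium (2R,6R)-2,6-dimethyl-4-oxo-14-phenyltetradecaneperoxoate | [Li+].[O-]OC(=O)[C@H](C)CC(=O)C[C@H](C)CCCCCCCCc1ccccc1 | intermediate (not isolated)
18 | (2R,6R)-2,6-dimethyl-4-oxo-14-phenyltetradecanoic acid | OC(=O)[C@H](C)CC(=O)C[C@H](C)CCCCCCCCc1ccccc1 | intermediate
19 | potassium methyl malonate (potassium 3-methoxy-3-oxopropanoate) | [K+].[O-]C(=O)CC(=O)OC | starting material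
20 | (2R,6R)-1-(imidazol-1-yl)-2,6-dimethyl-14-phenyltetradecane-1,4-dione (acyl imidazolide) | O=C([C@H](C)CC(=O)C[C@H](C)CCCCCCCCc1ccccc1)n1ccnc1 | intermediate (not isolated)
21 | magnesium bis(3-methoxy-3-oxopropanoate) (magnesium methyl malonate) | [Mg+2].[O-]C(=O)CC(=O)OC.[O-]C(=O)CC(=O)OC | intermediate (not isolated)
22 | methyl (4R,8R)-4,8-dimethyl-3,6-dioxo-16-phenylhexadecanoate | COC(=O)CC(=O)[C@H](C)CC(=O)C[C@H](C)CCCCCCCCc1ccccc1 | intermediate
23 | methyl 2-[(3S,4R,6S)-3,6-dihydroxy-4-methyl-6-[(2R)-2-methyl-10-phenyldecyl]-1,2-dioxan-3-yl]acetate (expected major anomer of an equilibrating mixture) | COC(=O)C[C@]1(O)OO[C@@](O)(C[C@H](C)CCCCCCCCc2ccccc2)C[C@H]1C | intermediate (not isolated)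
24 | methyl 2-[(3S,4R,6S)-3,6-dimethoxy-4-methyl-6-[(2R)-2-methyl-10-phenyldecyl]-1,2-dioxan-3-yl]acetate (expected major anomer; ketal epimers converge in step 12) | COC(=O)C[C@]1(OC)OO[C@@](OC)(C[C@H](C)CCCCCCCCc2ccccc2)C[C@H]1C | intermediate
25 | (3S,4R)-3-methoxy-3-(2-methoxy-2-oxoethyl)-4-methyl-6-[(2R)-2-methyl-10-phenyldecyl]-4,5-dihydro-3H-1,2-dioxin-1-ium trifluoromethanesulfonate (cyclic peroxycarbenium triflate) | COC(=O)C[C@]1(OC)O[O+]=C(C[C@H](C)CCCCCCCCc2ccccc2)C[C@H]1C.[O-]S(=O)(=O)C(F)(F)F | intermediate (not isolated)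
26 | methyl 2-[(3S,4R,6S)-3-methoxy-4,6-dimethyl-6-[(2R)-2-methyl-10-phenyldecyl]-1,2-dioxan-3-yl]acetate | COC(=O)C[C@]1(OC)OO[C@@](C)(C[C@H](C)CCCCCCCCc2ccccc2)C[C@H]1C | intermediate
27 | methyl 2-[(3S,4R,6S)-3-hydroxy-4,6-dimethyl-6-[(2R)-2-methyl-10-phenyldecyl]-1,2-dioxan-3-yl]acetate | COC(=O)C[C@]1(O)OO[C@@](C)(C[C@H](C)CCCCCCCCc2ccccc2)C[C@H]1C | target

**Step count and risks**

Total step count: 13. Longest linear sequence: 10 steps (steps 1–4, then 8–13); steps 5–7 form the shorter branch.

Steps most likely to fail: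

1. Step 12. Reduction of the O–O bond by the alkylaluminium, or Lewis-acid-triggered O–O heterolysis with carbon migration, may outrun ionisation of the C6–OMe bond; ionisation at C3 is a lesser concern. The fallback sets out from 22 and comes back to the route at 27, using only known chemistry. Wittig methylenation of the C6 ketone (Ph3PCH3Br, KOtBu in excess, THF; the β-keto ester sits as its potassium enolate and is spared) should give methyl (4R,8R)-4,8-dimethyl-6-methylidene-3-oxo-16-phenylhexadecanoate F1. Isayama–Mukaiyama peroxidation (Co(acac)2, O2, Et3SiH, 1,2-dichloroethane) should then place the silylperoxy group on the tertiary carbon and give methyl (4R,8R)-4,6,8-trimethyl-3-oxo-16-phenyl-6-[(triethylsilyl)peroxy]hexadecanoate F2 as both C6 epimers. Desilylation (aqueous HF in MeCN) frees the hydroperoxide, which closes on the C3 ketone to 27 and its C6 epimer, to be separated by chromatography. No organometallic meets the O–O bond, at the price of no control at C6.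

2. Step 11. Acid-catalysed cyclodehydration of the free 1,4-diketone to a furan (Paal–Knorr) and over-addition of H2O2 at the β-keto ester end (peroxylactone formation) may compete with the clip, and the ester-deactivated C3 hemiketal may resist exchange. The fallback sets out from 22 and comes back at 24, separating the two events so that the 1,4-diketone never meets acid. The peroxide bridge is closed first without any acid (H2O2, MeCN, rt) and the bis-hemiketal 23 is isolated. Only then are both anomeric hydroxyls exchanged for methoxy on the ring-closed peroxide (MeOH, HC(OMe)3, pyridinium p-toluenesulfonate), which can no longer dehydrate to a furan. No compound outside the list is made (F0).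

3. Step 13. Ionisation at the ester-deactivated C3 ketal may be slow, and forcing acid may keep the ring open long enough for enolisation toward C4 (epimerisation) or cause acid-induced cleavage of the peroxide. The fallback sets out from 22 and comes back at 27, replacing the methyl ketal by a fluoride-labile one. Step 11 is run in 2-(trimethylsilyl)ethanol in place of methanol to give methyl 2-[(3S,4R,6S)-4-methyl-6-[(2R)-2-methyl-10-phenyldecyl]-3,6-bis[2-(trimethylsilyl)ethoxy]-1,2-dioxan-3-yl]acetate F3. Methylation under the conditions of step 12 gives methyl 2-[(3S,4R,6S)-4,6-dimethyl-6-[(2R)-2-methyl-10-phenyldecyl]-3-[2-(trimethylsilyl)ethoxy]-1,2-dioxan-3-yl]acetate F4. Bu4NF buffered with AcOH (THF, 0 °C) then removes the silylethyl group by β-elimination under non-acidic conditions and leaves the hemiketal 27.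

**Further compounds**

F1 | step 12 | methyl (4R,8R)-4,8-dimethyl-6-methylidene-3-oxo-16-phenylhexadecanoate | COC(=O)CC(=O)[C@H](C)CC(=C)C[C@H](C)CCCCCCCCc1ccccc1
F2 | step 12 | methyl (4R,8R)-4,6,8-trimethyl-3-oxo-16-phenyl-6-[(triethylsilyl)peroxy]hexadecanoate (both C6 epimers) | COC(=O)CC(=O)[C@H](C)CC(C)(OO[Si](CC)(CC)CC)C[C@H](C)CCCCCCCCc1ccccc1
F0 | step 11 | none | none
F3 | step 13 | methyl 2-[(3S,4R,6S)-4-methyl-6-[(2R)-2-methyl-10-phenyldecyl]-3,6-bis[2-(trimethylsilyl)ethoxy]-1,2-dioxan-3-yl]acetate | COC(=O)C[C@]1(OCC[Si](C)(C)C)OO[C@@](OCC[Si](C)(C)C)(C[C@H](C)CCCCCCCCc2ccccc2)C[C@H]1C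
F4 | step 13 | methyl 2-[(3S,4R,6S)-4,6-dimethyl-6-[(2R)-2-methyl-10-phenyldecyl]-3-[2-(trimethylsilyl)ethoxy]-1,2-dioxan-3-yl]acetate | COC(=O)C[C@]1(OCC[Si](C)(C)C)OO[C@@](C)(C[C@H](C)CCCCCCCCc2ccccc2)C[C@H]1C
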